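**Retrosynthetic overview**
1. Endgame: the C=CH2 group comes from a primary allylic alcohol by reductive 1,3-transposition, the cis-bromohydrin from an α'-bromo enone by hydride reduction, and the dibromomethyl carbinol from a ring-B bromomethylidene diene by HOBr addition; the ring-A pattern comes from a dimedone vinylogous ester by Stork–Danheiser transposition.
2. Key disconnection (ring B): a one-pot Robinson-type spiro-annulation makes the bond from the spiro carbon to its saturated CH2 neighbour (Michael addition) and the ring-B C=C bond (aldol condensation), from a formylated dimedone vinylogous ester and methyl vinyl ketone.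
3. Enabling feature: in ring B the spiro carbon sits para to the carbinol carbon and is joined to it by a CH=CH arm and a CH2–CH2 arm, so with the carbinol carbon as a ketone ring B is a 4,4-disubstituted cyclohex-2-enone. The spiro carbon is also α to the ring-A carbon that ends as C=CH2, so it can be the central carbon of a 2-formyl ketone whose formyl carbon becomes the alkene CH next to the spiro centre.
4. Ring order: ring A is bought (dimedone), ring B is closed in the key step; the spiro stereocentre set there is the reference for the three later stereocentres.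

Key step: step 3

**Remarks (assumptions on the chemistry)**
- Names use spiro[5.5]undecane numbering: ring B = C1–C5 (C1=C2 alkene, C3 carbinol/carbonyl carbon), C6 = spiro carbon, ring A = C7–C11 (C7 carries the one-carbon substituent, C9 carbinol/carbonyl carbon, C10 the CHBr carbon, C11 the gem-dimethyl carbon).
- The spiro centre keeps one spatial arrangement from 6 onwards; its descriptor changes from R (7–13) to S (14–19) only because the C10 bromine raises the CIP rank of C11.
- Compounds 8–14 are expected as E/Z mixtures at the exocyclic C=CHBr bond; both isomers converge in step 8, so this geometry is left open in the SMILES.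
- The pseudoenantiomer of the cinchona catalyst in step 3 is chosen to deliver (1S)-6.

**Step 1**
Reactants: 1 dimedone (5,5-dimethylcyclohexane-1,3-dione); 2 2-methylpropan-1-ol (isobutanol)
Product: 3 5,5-dimethyl-3-(2-methylpropoxy)cyclohex-2-en-1-one
Conditions: p-TsOH·H2O (cat.), PhMe, reflux, Dean–Stark
Reagents that add atoms: none
Why: Acid-catalysed enol etherification of a cyclic 1,3-diketone with azeotropic removal of water (vinylogous ester formation); no stereocentre is formed.

**Step 2**
Reactants: 3 5,5-dimethyl-3-(2-methylpropoxy)cyclohex-2-en-1-one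
Product: 4 (6Z)-6-(hydroxymethylidene)-5,5-dimethyl-3-(2-methylpropoxy)cyclohex-2-en-1-one (chelated enol of the 6-formyl ketone)
Conditions: LiN(i-Pr)2, THF, −78 °C; HCO2CH2CF3, −78 → 0 °C; aq. HCl to pH 5
Reagents that add atoms: 2,2,2-trifluoroethyl formate, O=COCC(F)(F)F
Why: Kinetic deprotonation of a 3-alkoxy enone occurs at the α'-carbon (Stork–Danheiser regiochemistry) and Claisen-type C-formylation with the reactive formate should give the chelated hydroxymethylidene ketone, whose acidity drives the reaction; no stereocentre.

**Step 3**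
Reactants: 4 (6Z)-6-(hydroxymethylidene)-5,5-dimethyl-3-(2-methylpropoxy)cyclohex-2-en-1-one; 5 but-3-en-2-one (methyl vinyl ketone)
Product: 7 spiro dienedione (6R)-11,11-dimethyl-9-(2-methylpropoxy)spiro[5.5]undeca-1,8-diene-3,7-dione, via Michael adduct 6 (not isolated)
Conditions: 9-O-(9-phenanthryl)cupreidine or 9-O-(9-phenanthryl)cupreine (6'-hydroxy catalyst, 10 mol%, whichever pseudoenantiomer leads to (6R)-7), CH2Cl2, −20 °C; then pyrrolidine (0.3 equiv), AcOH (0.3 equiv), 40 °C, one pot
Reagents that add atoms: none
Why: The quinuclidine nitrogen of the catalyst deprotonates the acidic, chelated formyl ketone 4, and the ion-paired enolate adds through its doubly activated carbon to methyl vinyl ketone held by the catalyst 6'-OH, which forms the bond from the future spiro carbon to the CH2 group (Michael addition to 6). Pyrrolidinium acetate then converts the methyl ketone of 6 into its enamine, which attacks the aldehyde and, after loss of water, gives the ring-B C=C bond (aldol condensation), so the overall event is a Robinson-type annulation. The closest known reaction types are the cinchona-catalysed conjugate addition of cyclic α-substituted 1,3-dicarbonyl compounds to enones and the classical Michael–aldol spiro-annulation of 2-formylcycloalkanones with methyl vinyl ketone. Ring B is the only ring closed, by a 6-(enolexo)-exo-trig aldol cyclisation. The only new stereocentre, the quaternary spiro carbon, is set in the Michael step by the catalyst, which reads the two very different flanks of the planar enolate carbon (vinylogous-ester carbonyl against gem-dimethyl carbon), and it cannot epimerise afterwards because it bears no hydrogen. The step needs C-alkylation at this carbon, cyclisation of the methyl terminus onto the aldehyde, and no deformylation: the carbon between the two carbonyl groups is the only soft nucleophilic site, the aldehyde has no α-hydrogen and is far more electrophilic than the hindered vinylogous-ester carbonyl, only the methyl terminus gives a six-membered ring, and the weakly basic catalyst and buffered amine guard against retro-Claisen cleavage.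

**Step 4**
Reactants: 7 (6R)-11,11-dimethyl-9-(2-methylpropoxy)spiro[5.5]undeca-1,8-diene-3,7-dione
Product: 8 (6R)-3-(bromomethylidene)-11,11-dimethyl-9-(2-methylpropoxy)spiro[5.5]undeca-1,8-dien-7-one (E/Z mixture)
Conditions: [Ph3PCH2Br]Br, KOt-Bu, THF, −78 °C; then 7, −78 → 23 °C
Reagents that add atoms: (bromomethyl)triphenylphosphonium bromide, BrC[P+](c1ccccc1)(c1ccccc1)c1ccccc1.[Br-]
Why: Wittig bromomethylenation should occur at the ring-B enone carbonyl and not at the hindered vinylogous-ester carbonyl of ring A, and the 1-bromo-1,3-diene both masks the ketone for steps 5–7 and is the latent dibromomethyl carbinol; no stereocentre (alkene geometry immaterial).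

**Step 5**
Reactants: 8 (6R)-3-(bromomethylidene)-11,11-dimethyl-9-(2-methylpropoxy)spiro[5.5]undeca-1,8-dien-7-one
Product: 11 hydroxymethyl enone (6R)-3-(bromomethylidene)-7-(hydroxymethyl)-11,11-dimethylspiro[5.5]undeca-1,7-dien-9-one, via tertiary carbinol adduct 9 (not isolated), via methoxymethyl ether enone 10 (not isolated)
Conditions: Bu3SnCH2OCH2OMe, n-BuLi, THF, −78 °C; CeCl3, −78 °C; then 8, −78 → −40 °C; then 3 M HCl, THF/H2O, 45 °C
Reagents that add atoms: tributyl[(methoxymethoxy)methyl]stannane, CCCC[Sn](CCCC)(CCCC)COCOC; water, O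
Why: An α-alkoxymethyl organocerium reagent (tin–lithium exchange, then CeCl3 to suppress enolisation and bromine–metal exchange) adds 1,2 to the vinylogous-ester carbonyl, and aqueous acid then effects the Stork–Danheiser carbonyl transposition to the enone and cleaves the methoxymethyl acetal; the spiro centre is untouched and the carbinol centre of 9 is destroyed.

**Step 6**
Reactants: 11 (6R)-3-(bromomethylidene)-7-(hydroxymethyl)-11,11-dimethylspiro[5.5]undeca-1,7-dien-9-one
Product: 12 [(6R)-3-(bromomethylidene)-11,11-dimethyl-9-oxospiro[5.5]undeca-1,7-dien-7-yl]methyl 2,2-dimethylpropanoate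
Conditions: t-BuCOCl, pyridine, DMAP (cat.), CH2Cl2, 0 → 23 °C
Reagents that add atoms: pivaloyl chloride, CC(C)(C)C(=O)Cl
Why: Standard acylation of a primary allylic alcohol; the pivalate tolerates amide base, cannot act as an internal nucleophile towards the ring-B cation of step 8, and is removed by the hydride of step 9.

**Step 7**
Reactants: 12 [(6R)-3-(bromomethylidene)-11,11-dimethyl-9-oxospiro[5.5]undeca-1,7-dien-7-yl]methyl 2,2-dimethylpropanoate
Product: 14 [(6S,10S)-10-bromo-3-(bromomethylidene)-11,11-dimethyl-9-oxospiro[5.5]undeca-1,7-dien-7-yl]methyl 2,2-dimethylpropanoate, via silyl dienol ether 13 (not isolated)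
Conditions: LiN(i-Pr)2, Me3SiCl, THF, −78 °C; then NBS, THF, −78 → 0 °C
Reagents that add atoms: N-bromosuccinimide, O=C1CCC(=O)N1Br
Why: Kinetic α'-deprotonation of the enone at C10 (cross-conjugated enolate, trapped as the silyl dienol ether) and bromination with NBS should deliver bromine anti to the pseudoaxial CH2 arm of ring B at the spiro carbon, and the α-bromo ketone can equilibrate through its enol to the same epimer, with pseudoequatorial bromine on the side of the flat vinylic arm (10S).

**Step 8**
Reactants: 14 [(6S,10S)-10-bromo-3-(bromomethylidene)-11,11-dimethyl-9-oxospiro[5.5]undeca-1,7-dien-7-yl]methyl 2,2-dimethylpropanoate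
Product: 15 [(3R,6S,10S)-10-bromo-3-(dibromomethyl)-3-hydroxy-11,11-dimethyl-9-oxospiro[5.5]undeca-1,7-dien-7-yl]methyl 2,2-dimethylpropanoate
Conditions: NBS (1.05 equiv), NaHCO3, acetone/H2O (4:1), 0 °C, dark
Reagents that add atoms: N-bromosuccinimide, O=C1CCC(=O)N1Br; water, O
Why: Bromohydrin formation: Br+ adds to the bromine-bearing terminus of the diene (the electron-poor ring-A enone is inert) to give the tertiary allylic cation, and water should capture it at C3 along the axial trajectory of the ring-B half-chair in which C11 is pseudoequatorial and C7 pseudoaxial at the spiro carbon, which places OH cis to C11 and the CHBr2 group pseudoequatorial and cis to C7 (3R).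

**Step 9**
Reactants: 15 [(3R,6S,10S)-10-bromo-3-(dibromomethyl)-3-hydroxy-11,11-dimethyl-9-oxospiro[5.5]undeca-1,7-dien-7-yl]methyl 2,2-dimethylpropanoate
Product: 16 (3R,6S,9R,10S)-10-bromo-3-(dibromomethyl)-7-(hydroxymethyl)-11,11-dimethylspiro[5.5]undeca-1,7-diene-3,9-diol
Conditions: i-Bu2AlH (6 equiv), CH2Cl2, −78 → −40 °C; aq. potassium sodium tartrate
Reagents that add atoms: none
Why: i-Bu2AlH reduces the enone 1,2 and cleaves the pivalate, and hydride should reach C9 from the face opposite the pseudoaxial methyl group on C11 (equatorial attack, as in 3,3,5-trimethylcyclohexanone-type ketones), which places the hydroxyl axial and cis to the equatorial bromine (9R).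

**Step 10**
Reactants: 16 (3R,6S,9R,10S)-10-bromo-3-(dibromomethyl)-7-(hydroxymethyl)-11,11-dimethylspiro[5.5]undeca-1,7-diene-3,9-diol
Product: 19 mailiohydrin (3R,6S,9R,10S)-10-bromo-3-(dibromomethyl)-11,11-dimethyl-7-methylidenespiro[5.5]undec-1-ene-3,9-diol, via allylic sulfonylhydrazine 17 (not isolated), via allylic diazene 18 (not isolated)
Conditions: 2-O2NC6H4SO2NHNH2, PPh3, DEAD, N-methylmorpholine, −30 °C; then 23 °C
Reagents that add atoms: none
Why: Mitsunobu displacement of the primary allylic hydroxyl by the sulfonylhydrazide (the hindered secondary and the tertiary hydroxyls should not react), loss of arenesulfinic acid on warming and retro-ene loss of N2 from the monoalkyl diazene deliver hydrogen to C8 and move the double bond into the exocyclic position (reductive 1,3-transposition of an allylic alcohol); no stereocentre is formed or touched.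

**Compound list**
1 | dimedone (5,5-dimethylcyclohexane-1,3-dione) | O=C1CC(=O)CC(C)(C)C1 | starting material
2 | 2-methylpropan-1-ol (isobutanol) | CC(C)CO | starting material
3 | 5,5-dimethyl-3-(2-methylpropoxy)cyclohex-2-en-1-one | O=C1C=C(OCC(C)C)CC(C)(C)C1 | intermediate
4 | (6Z)-6-(hydroxymethylidene)-5,5-dimethyl-3-(2-methylpropoxy)cyclohex-2-en-1-one | O=C1C=C(OCC(C)C)CC(C)(C)/C1=C/O | intermediate
5 | but-3-en-2-one (methyl vinyl ketone) | CC(=O)C=C | starting material
6 | (1S)-6,6-dimethyl-4-(2-methylpropoxy)-2-oxo-1-(3-oxobutyl)cyclohex-3-ene-1-carbaldehyde | O=C1C=C(OCC(C)C)CC(C)(C)[C@]1(C=O)CCC(C)=O | intermediate (not isolated)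
7 | (6R)-11,11-dimethyl-9-(2-methylpropoxy)spiro[5.5]undeca-1,8-diene-3,7-dione | O=C1C=C(OCC(C)C)CC(C)(C)[C@@]12C=CC(=O)CC2 | intermediate
8 | (6R)-3-(bromomethylidene)-11,11-dimethyl-9-(2-methylpropoxy)spiro[5.5]undeca-1,8-dien-7-one (E/Z mixture) | O=C1C=C(OCC(C)C)CC(C)(C)[C@@]12C=CC(=CBr)CC2 | intermediate
9 | (6R)-3-(bromomethylidene)-7-[(methoxymethoxy)methyl]-11,11-dimethyl-9-(2-methylpropoxy)spiro[5.5]undeca-1,8-dien-7-ol (C7 epimers) | OC1(COCOC)C=C(OCC(C)C)CC(C)(C)[C@@]12C=CC(=CBr)CC2 | intermediate (not isolated)
10 | (6R)-3-(bromomethylidene)-7-[(methoxymethoxy)methyl]-11,11-dimethylspiro[5.5]undeca-1,7-dien-9-one | COCOCC1=CC(=O)CC(C)(C)[C@@]12C=CC(=CBr)CC2 | intermediate (not isolated)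
11 | (6R)-3-(bromomethylidene)-7-(hydroxymethyl)-11,11-dimethylspiro[5.5]undeca-1,7-dien-9-one | OCC1=CC(=O)CC(C)(C)[C@@]12C=CC(=CBr)CC2 | intermediate
12 | [(6R)-3-(bromomethylidene)-11,11-dimethyl-9-oxospiro[5.5]undeca-1,7-dien-7-yl]methyl 2,2-dimethylpropanoate | CC(C)(C)C(=O)OCC1=CC(=O)CC(C)(C)[C@@]12C=CC(=CBr)CC2 | intermediate
13 | [(6R)-3-(bromomethylidene)-11,11-dimethyl-9-(trimethylsilyloxy)spiro[5.5]undeca-1,7,9-trien-7-yl]methyl 2,2-dimethylpropanoate | CC(C)(C)C(=O)OCC1=CC(O[Si](C)(C)C)=CC(C)(C)[C@@]12C=CC(=CBr)CC2 | intermediate (not isolated)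
14 | [(6S,10S)-10-bromo-3-(bromomethylidene)-11,11-dimethyl-9-oxospiro[5.5]undeca-1,7-dien-7-yl]methyl 2,2-dimethylpropanoate | CC(C)(C)C(=O)OCC1=CC(=O)[C@@H](Br)C(C)(C)[C@@]12C=CC(=CBr)CC2 | intermediate
15 | [(3R,6S,10S)-10-bromo-3-(dibromomethyl)-3-hydroxy-11,11-dimethyl-9-oxospiro[5.5]undeca-1,7-dien-7-yl]methyl 2,2-dimethylpropanoate | CC(C)(C)C(=O)OCC1=CC(=O)[C@@H](Br)C(C)(C)[C@@]12C=C[C@@](O)(C(Br)Br)CC2 | intermediate
16 | (3R,6S,9R,10S)-10-bromo-3-(dibromomethyl)-7-(hydroxymethyl)-11,11-dimethylspiro[5.5]undeca-1,7-diene-3,9-diol | OCC1=C[C@@H](O)[C@@H](Br)C(C)(C)[C@@]12C=C[C@@](O)(C(Br)Br)CC2 | intermediate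
17 | N-{[(3R,6S,9R,10S)-10-bromo-3-(dibromomethyl)-3,9-dihydroxy-11,11-dimethylspiro[5.5]undeca-1,7-dien-7-yl]methyl}-2-nitrobenzenesulfonohydrazide (alkylated at the sulfonyl-bearing nitrogen) | NN(CC1=C[C@@H](O)[C@@H](Br)C(C)(C)[C@@]12C=C[C@@](O)(C(Br)Br)CC2)S(=O)(=O)c3ccccc3[N+](=O)[O-] | intermediate (not isolated)
18 | (3R,6S,9R,10S)-10-bromo-7-(diazenylmethyl)-3-(dibromomethyl)-11,11-dimethylspiro[5.5]undeca-1,7-diene-3,9-diol | N=NCC1=C[C@@H](O)[C@@H](Br)C(C)(C)[C@@]12C=C[C@@](O)(C(Br)Br)CC2 | intermediate (not isolated)
19 | mailiohydrin, (3R,6S,9R,10S)-10-bromo-3-(dibromomethyl)-11,11-dimethyl-7-methylidenespiro[5.5]undec-1-ene-3,9-diol | C=C1C[C@@H](O)[C@@H](Br)C(C)(C)[C@@]12C=C[C@@](O)(C(Br)Br)CC2 | target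

**Step count and risks**
Total step count: 10. Longest linear sequence: 10 steps (fully linear from dimedone).

Steps most likely to fail:

1. Step 3. The Michael addition at the carbon flanked by the gem-dimethyl group may be slow and show low enantiofacial discrimination, and retro-Claisen loss of the formyl group may compete during the amine-mediated cyclisation. Fallback: setting out from 4, condensation with L-valine diethylamide (cat. p-TsOH, molecular sieves, CH2Cl2) should give the chelated enaminone F1. Its Cu(OAc)2·H2O-catalysed conjugate addition to methyl vinyl ketone in acetone at 23 °C should give the α-quaternary imine F2 under auxiliary control (the auxiliary enantiomer is chosen to give the 1S centre). Cold aqueous HCl then releases the auxiliary and returns to the route at 6, which is cyclised with pyrrolidine and AcOH as in step 3.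

2. Step 8. Water may capture the bromo-allyl cation from the equatorial side or at the distal allylic carbon (1,4-addition), and the remaining ring-B alkene may be over-brominated. Fallback: setting out from 14, oxymercuration with Hg(OAc)2 in THF/H2O at 0 °C (bridged mercurinium ion, anti Markovnikov-type opening by water along the axial trajectory, no free allyl cation), followed by exchange with aqueous KBr, should give the α-bromo organomercuric bromide F3. Bromodemercuration with pyridinium tribromide in pyridine at −20 °C replaces mercury by bromine and comes back to the route at 15.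

3. Step 5. Bromine–metal exchange at the vinyl bromide, incomplete 1,2-addition to the hindered carbonyl, or incomplete acetal cleavage may occur. Fallback: setting out from 8, CeCl3-promoted addition of (i-PrO)Me2SiCH2MgCl (a Grignard-based hydroxymethyl anion equivalent) should give the β-hydroxysilane F4. Tamao–Fleming oxidation (KF, KHCO3, H2O2, THF/MeOH) gives the diol F5, and 1 M HCl in THF at 23 °C effects the Stork–Danheiser transposition and comes back to the route at 11 with no acetal to cleave.

**Further compounds**
F1 | step 3 | (6Z)-6-({[(2S)-1-(diethylamino)-3-methyl-1-oxobutan-2-yl]amino}methylidene)-5,5-dimethyl-3-(2-methylpropoxy)cyclohex-2-en-1-one (enaminone of 4) | O=C1C=C(OCC(C)C)CC(C)(C)/C1=C/N[C@@H](C(C)C)C(=O)N(CC)CC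
F2 | step 3 | imine of Michael adduct 6 with L-valine diethylamide | O=C1C=C(OCC(C)C)CC(C)(C)[C@]1(C=N[C@@H](C(C)C)C(=O)N(CC)CC)CCC(C)=O
F3 | step 8 | [(3R,6S,10S)-10-bromo-3-[bromo(bromomercurio)methyl]-3-hydroxy-11,11-dimethyl-9-oxospiro[5.5]undeca-1,7-dien-7-yl]methyl 2,2-dimethylpropanoate | CC(C)(C)C(=O)OCC1=CC(=O)[C@@H](Br)C(C)(C)[C@@]12C=C[C@@](O)(C(Br)[Hg]Br)CC2
F4 | step 5 | (6R)-3-(bromomethylidene)-7-{[dimethyl(propan-2-yloxy)silyl]methyl}-11,11-dimethyl-9-(2-methylpropoxy)spiro[5.5]undeca-1,8-dien-7-ol | CC(C)O[Si](C)(C)CC1(O)C=C(OCC(C)C)CC(C)(C)[C@@]12C=CC(=CBr)CC2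
F5 | step 5 | (6R)-3-(bromomethylidene)-7-(hydroxymethyl)-11,11-dimethyl-9-(2-methylpropoxy)spiro[5.5]undeca-1,8-dien-7-ol | OCC1(O)C=C(OCC(C)C)CC(C)(C)[C@@]12C=CC(=CBr)CC2
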